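## Structural features

The target is an achiral diaryl ether: two benzene rings joined only through one oxygen, with no stereogenic centre and no double-bond geometry to set, because both side-chain alkenes end in geminal methyl groups. Ring A is a methyl benzoate whose ester carbon C1 is flanked on both sides by oxygen, a prenyl ether at C2 and the bridging aryloxy oxygen at C6, with a methyl group at C4 and hydrogens at C3 and C5. Ring B carries the bridging oxygen at C1', a hydroxymethyl group at C2', a methoxy group at C4' and the second prenyl ether at C6'. The ether oxygen therefore sits between two ortho substituents on ring B and next to the ester on ring A. The fragile groups are the two aryl prenyl ethers (acid-labile, prone to Claisen shifts on heating) and the primary benzylic alcohol on an electron-rich ring (ionisable under acid). The methyl ester is shielded by its two ortho substituents and is the least sensitive group. The real difficulty is the tri-ortho-substituted C6–O–C1' linkage beside a 2,6-dioxygenated benzoate, together with the need to tell apart three oxygens on ring B and two on ring A. The key step exploits the fact that C1–C4 of ring A (ester carbon, oxygenated carbon, CH, methyl-bearing carbon) repeat the pattern of C3–C6 of a 3-carbomethoxy-4-alkoxy-6-methyl-2-pyrone, while C5–C6 (a CH and an aryloxy carbon) are the two carbons of an alkyne already bonded to the ring B oxygen.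

## Logic of the disconnections

25 to 24. The bond cut is the Si–O bond on the benzylic oxygen of ring B. The benzylic alcohol is the one group that could compete in an alkylation or ionise under acid, so it is unveiled last. Nothing is gained in skeleton, but the endgame becomes free of chemoselectivity questions. The forward step needs only fluoride, which leaves allyl aryl ethers, the diaryl ether and the hindered ester alone.

24 to 23. The two O–CH2 bonds of the prenyl ethers at C2 and C6' are cut. Allyl aryl ethers would not survive the heat of ring construction or an acidic deprotection, so both are attached after the core is complete and after the only acidic step. Ten carbons are removed in one operation with one reagent. The forward step must alkylate an ester-chelated phenol and a hindered phenol at oxygen, which calls for carbonate in a polar aprotic solvent.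

23 to 22. The two O–CH2OMe acetal bonds are cut. The same acetal is used on both rings so that one acid treatment frees both phenols. The demand is an acid mild enough to leave the triisopropylsilyl ether in place, since that ether keeps the benzylic carbon from ionising.

22 to 6 and 20 (through 21). The bonds cut are C1–C6 and C4–C5 of ring A, with a CO2 bridge formally re-inserted between C1 and C4. Cutting inside ring A rather than at the ether oxygen turns the hindered O–C6 bond into an O–C(sp) bond that can be made on a phenol. The tetrasubstituted benzoate is reduced to a pyrone that already carries ester, oxygen and methyl, plus an alkyne, and the route becomes convergent. The forward step must control orientation (aryloxy carbon next to the ester carbon) and must tolerate heating. For that reason no prenyl group is present, and the alkyne is an aryl ynol ether, which has no retro-ene pathway.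

6 to 5, and 5 to 1 and 2 (through 3 and 4). First the O–CH2 acetal bond at the C4 oxygen is cut. Then the lactone O–C2 bond and the C3–C4 bond are cut, which separates an acetoacetyl unit from a malonate. The gain is two bulk chemicals. The forward step requires C-acylation of the malonate enolate and closure of the enol oxygen onto one ester.

20 to 17, and 17 to 15 and 16 (through 18 and 19). The triple bond is traced back to a 1,2-dichlorovinyl ether, and the O–C(vinyl) bond is then cut to a phenol and a two-carbon chlorinated electrophile. The hindered aryl–O–C bond is thus made by adding a phenoxide to a small electrophile, without metal catalysis. The forward steps require that the organolithium neither metalates the ring nor attacks the silyl ether, so they are run cold with controlled stoichiometry.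

15 to 13 (through 14), 13 to 12, and 12 to 11. The C1'–O bond is replaced by a C1'–CHO bond, then the acetal O–CH2 bond is cut, then the O–CH3 bond of the oxygen that becomes the C6' oxygen is restored. The formyl group is used twice: it chelates and so singles out one of two methoxy groups, and it is then excised to leave the bridging oxygen. This returns the problem to a dimethoxy arene. The forward steps demand a demethylation that spares the silyl ether and an aryl (not hydride) migration in the oxidation.

11 to 9 (through 10), 9 to 8, and 8 to 7. The aryl–CHO bond is cut back to an aryl–Br bond, then the O–Si bond and the C–Br bond are cut. Bromination reliably selects the position beside the hydroxymethyl group, and halogen–lithium exchange places the formyl carbon there without exposing the silyl ether to the acidic medium of a direct electrophilic formylation. The gain is commercial 7. The demands are clean monobromination and exchange at low temperature.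

## Other disconnections considered

Alternative 1: The cut goes through ring B at C1'–C2' and C1'–C6', with ring B stored as a cyclohexenone spiro-fused at the future ether carbon.
- Forward key step: the C2 methylene of coumaranone A2 would add twice, under an alkoxide base, to the cross-conjugated alkoxy-ynone–enone A3 to give spirocycle A1 (racemic, either diastereomer usable). Dehydrogenation to dienone A4 and methoxide attack at the coumaranone carbonyl would then break the spiro C–C bond, aromatise ring B and deliver the ring A methyl ester in phenol A5.
- In favour: the congested C1'–O bond exists before ring B does, so no hindered aryl C–O bond is made. The double Michael addition is an ionic reaction near room temperature, milder than the heating the chosen cycloaddition needs; on this point the alternative is the better. The fragmentation would create the methyl ester and the C4' oxygen together.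
- Against: two stereocentres are built and then erased. Ring B needs an oxidation that the chosen plan avoids. The tert-butyl ynol ether in A3 is thermally labile. Methoxide could exchange the vinylogous ester alkoxy group of A4 instead of attacking the ketone, which would blur the distinction between the C4' and C6' oxygens. The aryl tert-butyl ether of A5 needs stronger acid than a methoxymethyl ether while a benzylic silyl ether is present.
- Comparison: on structure the two plans are equal in avoiding a direct diaryl ether coupling. On mechanism the chosen plan has one orientation question settled by polarity, whereas this one adds a chemoselectivity question in the fragmentation. On step economy it is estimated at 15 to 16 operations with about six after the key step, against 14 with three, so the chosen plan is shorter.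

Alternative 2: Ring B is the ring that is built, by cutting C2'–C3', C3'–C4', C5'–C6' and C6'–C1'.
- Forward key step: irradiation of diazo enone A7 (to be made from salicylate phenol A9) would trigger a Wolff rearrangement, forming C2'–C3', to a vinylketene. [2+2] cycloaddition with methoxyethyne A8, 4π ring opening of the cyclobutenone and 6π closure of the dienylketene would give phenol A6.
- In favour: the orientation is inherent in the polarity of the alkoxyalkyne, which is equal to the chosen plan in regiocontrol. The C4' methoxy group and the free C6' hydroxyl come out already differentiated, whereas the chosen route spends steps 6 to 8 on that; here the alternative is better. Ring A arrives with its prenyl ether in place, so the endgame is two steps instead of three, and the total is estimated at about ten operations; on step count the alternative is better.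
- Against: A7 requires enol ether formation from the hindered, ester-chelated A9 and a diazoketone synthesis with hazardous diazo reagents. The vinylketene carries a donor aryloxy group at its terminus, which lowers its electrophilicity in the [2+2] step. A8 is a very low-boiling, unstable reagent that must be prepared. A prenyl ether is exposed to ultraviolet light and to the heat of the electrocyclic cascade, where allyl shifts threaten. A four-bond cascade through several intermediates leaves more room for diversion than a single cycloaddition and extrusion.
- Comparison: on structure both plans build one arene onto an intact ether oxygen and are equal. On mechanism the chosen plan is a two-event thermal pericyclic sequence, against a four-event cascade that needs photochemistry. On step economy the alternative is better, but its key step is harder to secure.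

Alternative 3: The cut is at O–C6 and at the C1–carboxyl bond of ring A, and no ring is formed.
- Forward key step: fluoride would release a 3-alkoxyaryne from silyl triflate A11. The phenoxide of 15 would add at the aryne carbon remote from the acetal oxygen (C6), and the aryl anion at C1 would be trapped by carbon dioxide A12 to give acid A10. O-Methylation of A10 leads to 22.
- In favour: it uses 15 directly and dispenses with steps 9 and 10 and with the handling of an ynol ether; on that point it is better. It runs at room temperature. Its orientation is guided by the inductive bias of the 3-alkoxyaryne, which is as dependable as the orbital control of the chosen plan; on this the two are equal. The endgame is identical.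
- Against: a 2,6-disubstituted phenoxide is a hindered nucleophile and can itself be carbonated by A12, which lowers its reactivity. The aryl anion is strongly basic and may be protonated by the solvent before it meets A12, giving the ether without the carboxyl group. Three-component aryne couplings with A12 are best established for nitrogen nucleophiles. Fluoride is used in the presence of a silyl ether. A11 needs four or five steps (directed metalation, silylation, triflation), against two steps to 6.
- Comparison: on structure both plans set the ester carbon and the ether oxygen side by side in one step and are equal. On mechanism this is an ionic three-component cascade whose weak point is capture of the carbanion, against a pericyclic sequence whose weak point is rate. On step economy it is about equal (some 15 operations including the esterification).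

Key step: step 11

Remark: the target has no stereogenic element. The atom mapping of 6 and 20 onto 22 was checked position by position and needed no correction. The changes made concern the way to 11 (bromination and halogen–lithium exchange instead of direct formylation) and the order of the last three steps (prenylation before desilylation).

## Route

Step 1
Reactants: 1 2,2,6-trimethyl-4H-1,3-dioxin-4-one; 2 dimethyl malonate (dimethyl propanedioate)
Product: 5 methyl 4-hydroxy-6-methyl-2-oxo-2H-pyran-3-carboxylate, via acetylketene 3 (not isolated), via acetoacetylmalonate 4 (not isolated)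
Conditions: 2 (2 equiv), NaH (2 equiv), PhMe, rt; 1 added slowly at 110 °C; then 1 M HCl
Reagents that add atoms: none
Why: Retro-hetero-Diels–Alder cleavage of 1 at 110 °C releases acetylketene and acetone; the sodium enolate of 2 is C-acylated by the ketene (the acetoacetylation that diketene performs on malonates), and the enol oxygen of the new diketone closes onto one ester with loss of methoxide (Claisen-type lactonisation) to give the 4-hydroxy-2-pyrone as its conjugated enol.

Step 2
Reactants: 5 methyl 4-hydroxy-6-methyl-2-oxo-2H-pyran-3-carboxylate
Product: 6 methyl 4-(methoxymethoxy)-6-methyl-2-oxo-2H-pyran-3-carboxylate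
Conditions: MOMCl, i-Pr2NEt, CH2Cl2, 0 °C to rt
Reagents that add atoms: chloromethyl methyl ether (MOMCl), COCCl
Why: Williamson-type O-alkylation of the acidic vinylogous carboxylic acid by an oxocarbenium-like electrophile; the hard electrophile should react at the C4 oxygen, which keeps the 2-pyrone system, rather than at the lactone carbonyl oxygen.

Step 3
Reactants: 7 (3,5-dimethoxyphenyl)methanol
Product: 8 (2-bromo-3,5-dimethoxyphenyl)methanol
Conditions: NBS, MeCN, 0 °C to rt
Reagents that add atoms: N-bromosuccinimide (NBS), O=C1CCC(=O)N1Br
Why: Electrophilic aromatic bromination; the carbon para to one methoxy group and ortho to the other, beside the hydroxymethyl group, is strongly activated and less crowded than the carbon between the two methoxy groups, so monobromination there is expected.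

Step 4
Reactants: 8 (2-bromo-3,5-dimethoxyphenyl)methanol
Product: 9 [(2-bromo-3,5-dimethoxyphenyl)methoxy]tri(propan-2-yl)silane
Conditions: TIPSCl, imidazole, DMF, rt
Reagents that add atoms: chlorotri(propan-2-yl)silane (TIPSCl), CC(C)[Si](Cl)(C(C)C)C(C)C
Why: Standard silylation of a primary alcohol; the bulky silyl ether is chosen because it has to survive n-BuLi twice, a peracid, carbonate bases and prolonged heating.

Step 5
Reactants: 9 [(2-bromo-3,5-dimethoxyphenyl)methoxy]tri(propan-2-yl)silane
Product: 11 2,4-dimethoxy-6-({[tri(propan-2-yl)silyl]oxy}methyl)benzaldehyde, via aryllithium 10 (not isolated)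
Conditions: n-BuLi, THF, −78 °C; DMF, −78 °C to 0 °C; aq. NH4Cl
Reagents that add atoms: N,N-dimethylformamide (DMF), CN(C)C=O
Why: Bromine–lithium exchange is faster than any ring deprotonation at −78 °C and fixes the site of the new carbon; formylation of the aryllithium with DMF (Bouveault aldehyde synthesis) gives the aldehyde on aqueous work-up.

Step 6
Reactants: 11 2,4-dimethoxy-6-({[tri(propan-2-yl)silyl]oxy}methyl)benzaldehyde
Product: 12 2-hydroxy-4-methoxy-6-({[tri(propan-2-yl)silyl]oxy}methyl)benzaldehyde
Conditions: MgI2·OEt2 (1.5 equiv), PhMe, 70 °C; aq. NH4Cl
Reagents that add atoms: none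
Why: Chelation-controlled demethylation: magnesium binds the aldehyde oxygen and the ortho methoxy oxygen in a six-membered chelate and iodide removes that methyl group by SN2 displacement; the para methoxy group and the bulky silyl ether cannot chelate and should remain.

Step 7
Reactants: 12 2-hydroxy-4-methoxy-6-({[tri(propan-2-yl)silyl]oxy}methyl)benzaldehyde
Product: 13 4-methoxy-2-(methoxymethoxy)-6-({[tri(propan-2-yl)silyl]oxy}methyl)benzaldehyde
Conditions: MOMCl, i-Pr2NEt, CH2Cl2, 0 °C to 40 °C
Reagents that add atoms: chloromethyl methyl ether (MOMCl), COCCl
Why: Williamson-type acetalisation of the hydrogen-bonded salicylaldehyde hydroxyl; it places the oxygen that will later carry a prenyl group under the same protecting group as on ring A.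

Step 8
Reactants: 13 4-methoxy-2-(methoxymethoxy)-6-({[tri(propan-2-yl)silyl]oxy}methyl)benzaldehyde
Product: 15 4-methoxy-2-(methoxymethoxy)-6-({[tri(propan-2-yl)silyl]oxy}methyl)phenol, via aryl formate 14 (not isolated)
Conditions: mCPBA, CH2Cl2, 0 °C to rt; then K2CO3 (cat.), MeOH, 0 °C
Reagents that add atoms: 3-chloroperoxybenzoic acid (mCPBA), OOC(=O)c1cccc(Cl)c1
Why: Dakin-type oxidation run as a Baeyer–Villiger reaction: the aryl group, activated by an ortho and a para oxygen donor, migrates in preference to hydride in the Criegee intermediate, and the aryl formate is cleaved by mild methanolysis.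

Step 9
Reactants: 15 4-methoxy-2-(methoxymethoxy)-6-({[tri(propan-2-yl)silyl]oxy}methyl)phenol; 16 trichloroethylene (1,1,2-trichloroethene)
Product: 17 {[2-{[(E)-1,2-dichloroethenyl]oxy}-5-methoxy-3-(methoxymethoxy)phenyl]methoxy}tri(propan-2-yl)silane
Conditions: K2CO3, DMF, 70 °C
Reagents that add atoms: none
Why: Base converts trichloroethylene into dichloroacetylene in the flask and the phenoxide adds to it by anti addition, a known route from phenols, including ortho-substituted ones, to aryl (E)-1,2-dichlorovinyl ethers.

Step 10
Reactants: 17 {[2-{[(E)-1,2-dichloroethenyl]oxy}-5-methoxy-3-(methoxymethoxy)phenyl]methoxy}tri(propan-2-yl)silane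
Product: 20 {[2-(ethynyloxy)-5-methoxy-3-(methoxymethoxy)phenyl]methoxy}tri(propan-2-yl)silane, via chloroethynyl ether 18 (not isolated), via lithium acetylide 19 (not isolated)
Conditions: n-BuLi (2.3 equiv), THF, −78 °C to −40 °C; H2O, −78 °C; rapid filtration through basic Al2O3
Reagents that add atoms: none
Why: Deprotonation of the vinylic CH and elimination of LiCl give the chloroalkynyl ether, chlorine–lithium exchange with the second equivalent gives the lithium aryloxyacetylide, and protonation gives the terminal ynol ether (the dichlorovinyl ether route to ynol ethers); ring lithiation between the two ring oxygens is slow at −78 °C and would in any case be reversed by the water quench.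

Step 11
Reactants: 6 methyl 4-(methoxymethoxy)-6-methyl-2-oxo-2H-pyran-3-carboxylate; 20 {[2-(ethynyloxy)-5-methoxy-3-(methoxymethoxy)phenyl]methoxy}tri(propan-2-yl)silane
Product: 22 methyl 2-(methoxymethoxy)-6-[4-methoxy-2-(methoxymethoxy)-6-({[tri(propan-2-yl)silyl]oxy}methyl)phenoxy]-4-methylbenzoate, via bicyclic lactone 21 (not isolated)
Conditions: 6 (1.5 equiv), xylenes (1 M), 140 °C, sealed tube, Ar
Reagents that add atoms: none
Why: The electron-poor 2-pyrone, its LUMO lowered by the lactone carbonyl and the C3 ester, acts as the 4π diene across C3 and C6 toward the electron-rich ynol ether in an inverse-demand Diels–Alder reaction. The transition state is asynchronous: the bond from the nucleophilic terminal CH of the alkyne to the electrophilic methyl-bearing C6 leads, and the bond from the oxygen-bearing alkyne carbon to C3 follows. The bridged adduct 21 then loses CO2 by retro-[4+2] and aromatises, so ring A is closed by an intermolecular [4+2] cycloaddition that forms both ring bonds (C1–C6 and C4–C5 of the benzoate) and is made aromatic by extrusion. The closest known reaction type is the cycloaddition of 2-pyrone-3-carboxylates with ynamines, alkoxyalkynes and ketene acetals, which gives benzoates and salicylates with the heteroatom next to the ester. No stereocentre is created in 22; the two bridgehead centres of 21 are transient and vanish on aromatisation. The selectivity needed is orientation, aryloxy carbon next to ester carbon, and it is secured by matched polarity: the largest LUMO coefficient of the diene lies at C6 and the largest HOMO coefficient of the ynol ether at its terminal carbon. Chemoselectivity is secured by the substrate: no prenyl group is present to undergo a Claisen shift, an aryl ynol ether has no β-hydrogen for retro-ene loss of a ketene, and the acetals and the silyl ether are inert to neutral heating. The C4 alkoxy group and the aryl group on the ynol ether oxygen both lower reactivity, which is why high concentration and 140 °C are specified.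

Step 12
Reactants: 22 methyl 2-(methoxymethoxy)-6-[4-methoxy-2-(methoxymethoxy)-6-({[tri(propan-2-yl)silyl]oxy}methyl)phenoxy]-4-methylbenzoate
Product: 23 methyl 2-hydroxy-6-[2-hydroxy-4-methoxy-6-({[tri(propan-2-yl)silyl]oxy}methyl)phenoxy]-4-methylbenzoate
Conditions: HCl in MeOH (1.25 M, 0.5 equiv), MeOH/CH2Cl2, 0 °C to rt
Reagents that add atoms: none
Why: Acid-catalysed transacetalisation: each aryl methoxymethyl ether is protonated, releases the phenol and the oxocarbenium ion is trapped by methanol as dimethoxymethane; phenolic acetals of this kind cleave much faster than a primary triisopropylsilyl ether in dilute acid, and the retained silyl ether keeps the benzylic carbon from ionising.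

Step 13
Reactants: 23 methyl 2-hydroxy-6-[2-hydroxy-4-methoxy-6-({[tri(propan-2-yl)silyl]oxy}methyl)phenoxy]-4-methylbenzoate
Product: 24 methyl 2-[4-methoxy-2-[(3-methylbut-2-en-1-yl)oxy]-6-({[tri(propan-2-yl)silyl]oxy}methyl)phenoxy]-4-methyl-6-[(3-methylbut-2-en-1-yl)oxy]benzoate
Conditions: prenyl bromide (3 equiv), K2CO3, DMF, rt to 50 °C
Reagents that add atoms: 1-bromo-3-methylbut-2-ene (prenyl bromide), CC(C)=CCBr
Why: Double Williamson etherification; under carbonate in a polar aprotic solvent both phenoxides, the ester-chelated one on ring A and the hindered one on ring B, should be alkylated at oxygen by the primary allylic bromide, and no free alcohol is present to compete.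

Step 14
Reactants: 24 methyl 2-[4-methoxy-2-[(3-methylbut-2-en-1-yl)oxy]-6-({[tri(propan-2-yl)silyl]oxy}methyl)phenoxy]-4-methyl-6-[(3-methylbut-2-en-1-yl)oxy]benzoate
Product: 25 methyl 2-[2-(hydroxymethyl)-4-methoxy-6-[(3-methylbut-2-en-1-yl)oxy]phenoxy]-4-methyl-6-[(3-methylbut-2-en-1-yl)oxy]benzoate
Conditions: TBAF, THF, 0 °C to rt; aq. NH4Cl
Reagents that add atoms: none
Why: Fluoride-driven cleavage of the Si–O bond, paid for by the strong Si–F bond; the prenyl ethers, the diaryl ether and the hindered methyl ester are inert to these mildly basic conditions, so the benzylic alcohol is released last and without acid.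

## Compound list

1 | 2,2,6-trimethyl-4H-1,3-dioxin-4-one | CC1=CC(=O)OC(C)(C)O1 | starting material
2 | dimethyl malonate (dimethyl propanedioate) | COC(=O)CC(=O)OC | starting material
3 | acetylketene (but-1-ene-1,3-dione) | CC(=O)C=C=O | intermediate
4 | dimethyl 2-(3-oxobutanoyl)propanedioate (acetoacetylmalonate) | CC(=O)CC(=O)C(C(=O)OC)C(=O)OC | intermediate
5 | methyl 4-hydroxy-6-methyl-2-oxo-2H-pyran-3-carboxylate | COC(=O)C1=C(O)C=C(C)OC1=O | intermediate
6 | methyl 4-(methoxymethoxy)-6-methyl-2-oxo-2H-pyran-3-carboxylate | COCOC1=C(C(=O)OC)C(=O)OC(C)=C1 | intermediate
7 | (3,5-dimethoxyphenyl)methanol | COc1cc(CO)cc(OC)c1 | starting material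
8 | (2-bromo-3,5-dimethoxyphenyl)methanol | COc1cc(CO)c(Br)c(OC)c1 | intermediate
9 | [(2-bromo-3,5-dimethoxyphenyl)methoxy]tri(propan-2-yl)silane | COc1cc(CO[Si](C(C)C)(C(C)C)C(C)C)c(Br)c(OC)c1 | intermediate
10 | [2,4-dimethoxy-6-({[tri(propan-2-yl)silyl]oxy}methyl)phenyl]lithium | COc1cc(CO[Si](C(C)C)(C(C)C)C(C)C)c([Li])c(OC)c1 | intermediate
11 | 2,4-dimethoxy-6-({[tri(propan-2-yl)silyl]oxy}methyl)benzaldehyde | COc1cc(CO[Si](C(C)C)(C(C)C)C(C)C)c(C=O)c(OC)c1 | intermediate
12 | 2-hydroxy-4-methoxy-6-({[tri(propan-2-yl)silyl]oxy}methyl)benzaldehyde | COc1cc(O)c(C=O)c(CO[Si](C(C)C)(C(C)C)C(C)C)c1 | intermediate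
13 | 4-methoxy-2-(methoxymethoxy)-6-({[tri(propan-2-yl)silyl]oxy}methyl)benzaldehyde | COCOc1cc(OC)cc(CO[Si](C(C)C)(C(C)C)C(C)C)c1C=O | intermediate
14 | 4-methoxy-2-(methoxymethoxy)-6-({[tri(propan-2-yl)silyl]oxy}methyl)phenyl formate | COCOc1cc(OC)cc(CO[Si](C(C)C)(C(C)C)C(C)C)c1OC=O | intermediate
15 | 4-methoxy-2-(methoxymethoxy)-6-({[tri(propan-2-yl)silyl]oxy}methyl)phenol | COCOc1cc(OC)cc(CO[Si](C(C)C)(C(C)C)C(C)C)c1O | intermediate
16 | trichloroethylene (1,1,2-trichloroethene) | ClC=C(Cl)Cl | starting material
17 | {[2-{[(E)-1,2-dichloroethenyl]oxy}-5-methoxy-3-(methoxymethoxy)phenyl]methoxy}tri(propan-2-yl)silane | Cl/C=C(/Cl)Oc1c(CO[Si](C(C)C)(C(C)C)C(C)C)cc(OC)cc1OCOC | intermediate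
18 | {[2-[(chloroethynyl)oxy]-5-methoxy-3-(methoxymethoxy)phenyl]methoxy}tri(propan-2-yl)silane | ClC#COc1c(CO[Si](C(C)C)(C(C)C)C(C)C)cc(OC)cc1OCOC | intermediate
19 | lithium 2-[4-methoxy-2-(methoxymethoxy)-6-({[tri(propan-2-yl)silyl]oxy}methyl)phenoxy]ethyn-1-ide | [Li]C#COc1c(CO[Si](C(C)C)(C(C)C)C(C)C)cc(OC)cc1OCOC | intermediate
20 | {[2-(ethynyloxy)-5-methoxy-3-(methoxymethoxy)phenyl]methoxy}tri(propan-2-yl)silane | C#COc1c(CO[Si](C(C)C)(C(C)C)C(C)C)cc(OC)cc1OCOC | intermediate
21 | methyl 8-[4-methoxy-2-(methoxymethoxy)-6-({[tri(propan-2-yl)silyl]oxy}methyl)phenoxy]-5-(methoxymethoxy)-1-methyl-3-oxo-2-oxabicyclo[2.2.2]octa-5,7-diene-4-carboxylate (racemic, transient) | CC12OC(=O)C(C(=O)OC)(C(OCOC)=C1)C(Oc1c(CO[Si](C(C)C)(C(C)C)C(C)C)cc(OC)cc1OCOC)=C2 | intermediate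
22 | methyl 2-(methoxymethoxy)-6-[4-methoxy-2-(methoxymethoxy)-6-({[tri(propan-2-yl)silyl]oxy}methyl)phenoxy]-4-methylbenzoate | COCOc1cc(C)cc(Oc2c(CO[Si](C(C)C)(C(C)C)C(C)C)cc(OC)cc2OCOC)c1C(=O)OC | intermediate
23 | methyl 2-hydroxy-6-[2-hydroxy-4-methoxy-6-({[tri(propan-2-yl)silyl]oxy}methyl)phenoxy]-4-methylbenzoate | COC(=O)c1c(O)cc(C)cc1Oc1c(CO[Si](C(C)C)(C(C)C)C(C)C)cc(OC)cc1O | intermediate
24 | methyl 2-[4-methoxy-2-[(3-methylbut-2-en-1-yl)oxy]-6-({[tri(propan-2-yl)silyl]oxy}methyl)phenoxy]-4-methyl-6-[(3-methylbut-2-en-1-yl)oxy]benzoate | COC(=O)c1c(OCC=C(C)C)cc(C)cc1Oc1c(CO[Si](C(C)C)(C(C)C)C(C)C)cc(OC)cc1OCC=C(C)C | intermediate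
25 | methyl 2-[2-(hydroxymethyl)-4-methoxy-6-[(3-methylbut-2-en-1-yl)oxy]phenoxy]-4-methyl-6-[(3-methylbut-2-en-1-yl)oxy]benzoate | COC(=O)c1c(OCC=C(C)C)cc(C)cc1Oc1c(CO)cc(OC)cc1OCC=C(C)C | target

## Step count and risk assessment

Total step count: 14. Longest linear sequence: 12 steps (from 7 through steps 3 to 14); the two-step pyrone arm (steps 1 and 2) joins at step 11.

Least certain steps:

Step 11 (key step). The cycloaddition may be too slow, because the C4 alkoxy group raises the diene LUMO and an aryl ynol ether is less nucleophilic than an alkyl ynol ether or an ynamine. The second bond must also form at the quaternary ester-bearing carbon beside a di-ortho-substituted aryloxy group. Prolonged heating would then favour hydration or oligomerisation of the ynol ether over cycloaddition. The fallback makes the diene more electron-poor and sets out from 5 and 20. Acetylation of 5 (Ac2O, Et3N, CH2Cl2, 0 °C) should give methyl 4-(acetyloxy)-6-methyl-2-oxo-2H-pyran-3-carboxylate F1, whose acyloxy group is a far weaker donor than an alkoxy group. Cycloaddition of F1 with 20 and loss of CO2 should then proceed at lower temperature to methyl 2-(acetyloxy)-6-[4-methoxy-2-(methoxymethoxy)-6-({[tri(propan-2-yl)silyl]oxy}methyl)phenoxy]-4-methylbenzoate F2. Methanolic HCl should cleave the aryl acetate by transesterification together with the ring B acetal, and the route is rejoined at 23.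

Step 1. The thermally generated ketene may dimerise or acylate the enolate at oxygen, and ring closure may stop at the open-chain stage, giving mixtures. The fallback sets out from 2 and uses a preformed acetoacetyl donor at low temperature instead of a ketene generated at 110 °C: sodium dimethyl malonate is acylated with commercial diketene (THF, 0 °C), then warmed to close the lactone through the same intermediate 4, returning at 5. No new compound is involved.

Step 6. The Lewis-acidic iodide may cause loss of the silyl ether or cleavage at the benzylic C–O bond, or the discrimination between the two methoxy groups may be incomplete. The fallback sets out from 7 and keeps the benzylic oxygen as an acetate until the demethylation is over: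
- acetylation (Ac2O, pyridine) to (3,5-dimethoxyphenyl)methyl acetate F3;
- Vilsmeier–Haack formylation (POCl3, DMF) para to one methoxy group to (2-formyl-3,5-dimethoxyphenyl)methyl acetate F4;
- chelation-controlled demethylation with BCl3 (CH2Cl2, −78 to 0 °C), which an acetate tolerates, to (2-formyl-3-hydroxy-5-methoxyphenyl)methyl acetate F5;
- MOMCl and i-Pr2NEt to [2-formyl-5-methoxy-3-(methoxymethoxy)phenyl]methyl acetate F6;
- K2CO3 in MeOH to 2-(hydroxymethyl)-4-methoxy-6-(methoxymethoxy)benzaldehyde F7;
- silylation with TIPSCl and imidazole, which returns to the route at 13.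

Step 10. The terminal ynol ether may decompose during isolation, by hydration on contact with moist or acidic surfaces or by oligomerisation on concentration; incomplete chlorine–lithium exchange is a lesser concern. The fallback sets out from 19 in the flask and stores the alkyne in silyl-capped form. Quenching 19 with chlorotrimethylsilane instead of water should give {[5-methoxy-3-(methoxymethoxy)-2-{[(trimethylsilyl)ethynyl]oxy}phenyl]methoxy}tri(propan-2-yl)silane F8, which should tolerate chromatography and storage. K2CO3 in MeOH at 0 °C removes the alkynyl silyl group just before use, returning at 20.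

Step 12. The silyl ether may be partly lost, followed by acid-promoted ionisation of the freed benzylic alcohol and capture by methanol; cleavage of the more hindered acetal may also be slow. The fallback sets out from 22 and removes all three protecting groups in water, where a benzylic cation can only return the alcohol. Aqueous HCl in THF (40 °C) should give methyl 2-hydroxy-6-[2-hydroxy-6-(hydroxymethyl)-4-methoxyphenoxy]-4-methylbenzoate F9. Carbonate-mediated prenylation (prenyl bromide, K2CO3, acetone), selective for the two phenols over the primary alcohol, then leads directly to 25.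

## Further compounds

F1 | step 11 | methyl 4-(acetyloxy)-6-methyl-2-oxo-2H-pyran-3-carboxylate | CC(=O)OC1=C(C(=O)OC)C(=O)OC(C)=C1
F2 | step 11 | methyl 2-(acetyloxy)-6-[4-methoxy-2-(methoxymethoxy)-6-({[tri(propan-2-yl)silyl]oxy}methyl)phenoxy]-4-methylbenzoate | CC(=O)Oc1cc(C)cc(Oc2c(CO[Si](C(C)C)(C(C)C)C(C)C)cc(OC)cc2OCOC)c1C(=O)OC
F0 | step 1 | none | none
F3 | step 6 | (3,5-dimethoxyphenyl)methyl acetate | COc1cc(COC(C)=O)cc(OC)c1
F4 | step 6 | (2-formyl-3,5-dimethoxyphenyl)methyl acetate | COc1cc(COC(C)=O)c(C=O)c(OC)c1
F5 | step 6 | (2-formyl-3-hydroxy-5-methoxyphenyl)methyl acetate | COc1cc(O)c(C=O)c(COC(C)=O)c1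
F6 | step 6 | [2-formyl-5-methoxy-3-(methoxymethoxy)phenyl]methyl acetate | COCOc1cc(OC)cc(COC(C)=O)c1C=O
F7 | step 6 | 2-(hydroxymethyl)-4-methoxy-6-(methoxymethoxy)benzaldehyde | COCOc1cc(OC)cc(CO)c1C=O
F8 | step 10 | {[5-methoxy-3-(methoxymethoxy)-2-{[(trimethylsilyl)ethynyl]oxy}phenyl]methoxy}tri(propan-2-yl)silane | C[Si](C)(C)C#COc1c(CO[Si](C(C)C)(C(C)C)C(C)C)cc(OC)cc1OCOC
F9 | step 12 | methyl 2-hydroxy-6-[2-hydroxy-6-(hydroxymethyl)-4-methoxyphenoxy]-4-methylbenzoate | COC(=O)c1c(O)cc(C)cc1Oc1c(CO)cc(OC)cc1O
A1 | alternative 1 | 6'-tert-butoxy-4-(methoxymethoxy)-6-methyl-2'-({[tri(propan-2-yl)silyl]oxy}methyl)-3H-spiro[1-benzofuran-2,1'-cyclohex-5'-ene]-3,4'-dione (racemic, either diastereomer) | COCOc1cc(C)cc2OC3(C(=O)c12)C(OC(C)(C)C)=CC(=O)CC3CO[Si](C(C)C)(C(C)C)C(C)C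
A2 | alternative 1 | 4-(methoxymethoxy)-6-methyl-1-benzofuran-3(2H)-one | COCOc1cc(C)cc2OCC(=O)c12
A3 | alternative 1 | (E)-1-tert-butoxy-6-{[tri(propan-2-yl)silyl]oxy}hex-4-en-1-yn-3-one | CC(C)(C)OC#CC(=O)/C=C/CO[Si](C(C)C)(C(C)C)C(C)C
A4 | alternative 1 | 6'-tert-butoxy-4-(methoxymethoxy)-6-methyl-2'-({[tri(propan-2-yl)silyl]oxy}methyl)-3H-spiro[1-benzofuran-2,1'-cyclohexa-2',5'-diene]-3,4'-dione (racemic) | COCOc1cc(C)cc2OC3(C(=O)c12)C(OC(C)(C)C)=CC(=O)C=C3CO[Si](C(C)C)(C(C)C)C(C)C
A5 | alternative 1 | methyl 2-[2-tert-butoxy-4-hydroxy-6-({[tri(propan-2-yl)silyl]oxy}methyl)phenoxy]-6-(methoxymethoxy)-4-methylbenzoate | COCOc1cc(C)cc(Oc2c(CO[Si](C(C)C)(C(C)C)C(C)C)cc(O)cc2OC(C)(C)C)c1C(=O)OC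
A6 | alternative 2 | methyl 2-[2-({[tert-butyl(dimethyl)silyl]oxy}methyl)-6-hydroxy-4-methoxyphenoxy]-4-methyl-6-[(3-methylbut-2-en-1-yl)oxy]benzoate | COC(=O)c1c(OCC=C(C)C)cc(C)cc1Oc1c(CO[Si](C)(C)C(C)(C)C)cc(OC)cc1O
A7 | alternative 2 | methyl 2-{[(1E)-2-({[tert-butyl(dimethyl)silyl]oxy}methyl)-4-diazo-3-oxobut-1-en-1-yl]oxy}-4-methyl-6-[(3-methylbut-2-en-1-yl)oxy]benzoate | COC(=O)c1c(OCC=C(C)C)cc(C)cc1O/C=C(\CO[Si](C)(C)C(C)(C)C)C(=O)C=[N+]=[N-]
A8 | alternative 2 | methoxyethyne | COC#C
A9 | alternative 2 | methyl 2-hydroxy-4-methyl-6-[(3-methylbut-2-en-1-yl)oxy]benzoate | COC(=O)c1c(O)cc(C)cc1OCC=C(C)C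
A10 | alternative 3 | 2-(methoxymethoxy)-6-[4-methoxy-2-(methoxymethoxy)-6-({[tri(propan-2-yl)silyl]oxy}methyl)phenoxy]-4-methylbenzoic acid | COCOc1cc(C)cc(Oc2c(CO[Si](C(C)C)(C(C)C)C(C)C)cc(OC)cc2OCOC)c1C(=O)O
A11 | alternative 3 | 3-(methoxymethoxy)-5-methyl-2-(trimethylsilyl)phenyl trifluoromethanesulfonate | COCOc1cc(C)cc(OS(=O)(=O)C(F)(F)F)c1[Si](C)(C)C
A12 | alternative 3 | carbon dioxide | O=C=O
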